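**Retrosynthetic overview**
- The acid comes from its tert-butyl ester, and the C6 ketone from allylic C–H oxidation of the C7=C8 alkene.
- Key disconnection C13–C16: a Z-enol triflate is coupled with acetoxymethylzinc bromide, an acetoxymethyl carbanion equivalent, which fixes the 13Z geometry; the triflate comes from a β-keto ester made from a Weinreb amide and tert-butyl acetate enolate.
- The C7=C8 alkene comes from dehydration of the C8 alcohol and exo-to-endo isomerisation, after opening of a δ-lactone.
- Rings A and B form in one enantioselective proton-initiated cyclisation of (4E,8E)-farnesylacetic acid: ring A closes first, then ring B, then the lactone ring, which is opened again later.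
- The acid comes from (2E,6E)-farnesol and the dianion of acetic acid.

Assumption: the target SMILES encodes 5R,9R,10S,13Z, the ent-labdane series, so the natural-series chiral pool (sclareol-derived lactones) would give the wrong enantiomer and the decalin is built by reagent-controlled cyclisation; lactone 6 is brought to ≥98% ee by recrystallisation.

**Step 1**
Reactants: 1 (2E,6E)-farnesol
Product: 2 (2E,6E)-farnesyl bromide
Conditions: PBr3 (0.4 equiv), Et2O, −10 °C
Reagents that add atoms: phosphorus tribromide, BrP(Br)Br
Why: Bromination of a primary allylic alcohol with PBr3 is an SN2 displacement of the phosphite ester that at low temperature gives the primary bromide without allylic shift or loss of E geometry, and no stereocenter is formed.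

**Step 2**
Reactants: 2 (2E,6E)-farnesyl bromide; 3 acetic acid
Product: 5 (4E,8E)-5,9,13-trimethyltetradeca-4,8,12-trienoic acid (farnesylacetic acid), via dilithium acetate dianion 4 (not isolated)
Conditions: CH3CO2H, LiN(i-Pr)2 (2.2 equiv), THF/DMPU, 0 to 40 °C; then 2, 0 °C to rt; aq HCl
Reagents that add atoms: acetic acid (compound 3), CC(=O)O
Why: Alkylation of a carboxylic acid dianion with a primary allylic bromide goes by SN2 at C1 and adds the two carbons that become C12 and C13, leaving both trisubstituted alkenes E.

**Step 3**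
Reactants: 5 (4E,8E)-5,9,13-trimethyltetradeca-4,8,12-trienoic acid
Product: 6 ent-ambreinolide, (5R,8S,9S,10R)-14,15,16-trinorlabdan-13,8-olide (trans-decalin; lactone C8–O bond trans to the C9–C11 bond)
Conditions: SnCl4 (2 equiv), (S)-2′-(2-fluorobenzyloxy)-1,1′-binaphthalen-2-ol (2.2 equiv), toluene, −78 °C, 3 d; recrystallisation from hexane
Reagents that add atoms: none
Why: This is a Yamamoto-type enantioselective proton-initiated polyene cyclisation with a Lewis acid-assisted chiral Brønsted acid, in which the chiral proton donor protonates one face of the terminal alkene, ring A and then ring B close through chair–chair transition states of the E,E-triene (trans fusion, C9 chain equatorial) and the acid traps the C8 cation anti to the new C9–C10 bond, so C5, C9 and C10 are set together in the ent series by the (S)-ligand (antipode of the ligand that gives the natural series) and recrystallisation raises the ee.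

**Step 4**
Reactants: 6 ent-ambreinolide
Product: 7 (5R,8S,9S,10R)-8-hydroxy-N-methoxy-N-methyl-14,15,16-trinorlabdan-13-amide (equatorial tertiary OH)
Conditions: MeNH(OMe)·HCl, i-PrMgCl (3 equiv), THF, −20 to 0 °C
Reagents that add atoms: N,O-dimethylhydroxylamine hydrochloride, CNOC.Cl
Why: Weinreb aminolysis of the lactone by the chloromagnesium amide is an acyl substitution that expels the tertiary alkoxide, gives a hydroxy amide that cannot relactonise easily, and touches no stereocenter.

**Step 5**
Reactants: 7 (5R,8S,9S,10R)-8-hydroxy-N-methoxy-N-methyl-14,15,16-trinorlabdan-13-amide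
Product: 8 (5R,9R,10R)-N-methoxy-N-methyl-14,15,16-trinorlabd-8(17)-en-13-amide (exocyclic alkene)
Conditions: SOCl2, pyridine, CH2Cl2, −78 °C
Reagents that add atoms: none
Why: Chlorosulfite dehydration of the equatorial tertiary alcohol (E2-type, as in the sclareol to manool-type dehydration) removes the C8 stereocenter and favours the exocyclic alkene because only the C17 methyl hydrogens are antiperiplanar to the C–O bond, and the minor C7=C8 isomer formed alongside is compound 9 and is carried along.

**Step 6**
Reactants: 8 (5R,9R,10R)-N-methoxy-N-methyl-14,15,16-trinorlabd-8(17)-en-13-amide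
Product: 9 (5R,9R,10R)-N-methoxy-N-methyl-14,15,16-trinorlabd-7-en-13-amide
Conditions: chloro[N,N′-bis(3,5-di-tert-butylsalicylidene)-1,2-cyclohexanediaminato]cobalt, Co(C36H52N2O2)Cl (3 mol%), PhSiH3 (6 mol%), benzene, rt
Reagents that add atoms: none
Why: In this cobalt hydride hydrogen-atom-transfer alkene isomerisation (Shenvi type), H-atom addition to the exocyclic CH2 gives the tertiary C8 radical and H-atom abstraction from the accessible C7 methylene, not from the hindered tertiary C9–H, gives the trisubstituted C7=C8 alkene under kinetic control with C9 untouched.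

**Step 7**
Reactants: 9 (5R,9R,10R)-N-methoxy-N-methyl-14,15,16-trinorlabd-7-en-13-amide; 10 tert-butyl acetate
Product: 12 tert-butyl (5R,9R,10R)-13-oxo-16-norlabd-7-en-15-oate, via lithium tert-butyl acetate enolate 11 (not isolated)
Conditions: t-BuOAc, LiN(i-Pr)2 (2.5 equiv), THF, −78 °C; then 9, −78 to −20 °C; aq NH4Cl
Reagents that add atoms: tert-butyl acetate (compound 10), CC(=O)OC(C)(C)C
Why: Claisen-type acylation of the ester enolate by the Weinreb amide forms the C13–C14 bond through a chelated tetrahedral intermediate that prevents over-addition, and no stereocenter is formed.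

**Step 8**
Reactants: 12 tert-butyl (5R,9R,10R)-13-oxo-16-norlabd-7-en-15-oate
Product: 13 tert-butyl (5R,9R,10R,13Z)-13-[(trifluoromethylsulfonyl)oxy]-16-norlabda-7,13-dien-15-oate (triflate cis to the ester)
Conditions: Tf2O, saturated aq LiOH, toluene, 5 °C
Reagents that add atoms: trifluoromethanesulfonic anhydride, O=S(=O)(OS(=O)(=O)C(F)(F)F)C(F)(F)F
Why: O-Triflation of the lithium-chelated Z-enolate of the β-keto ester (Frantz conditions) fixes the enol triflate geometry with the triflate cis to the ester, which is the geometry needed at C13=C14.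

**Step 9 (key step)**
Reactants: 13 tert-butyl (5R,9R,10R,13Z)-13-[(trifluoromethylsulfonyl)oxy]-16-norlabda-7,13-dien-15-oate; 14 bromomethyl acetate
Product: 16 tert-butyl (5R,9R,10R,13Z)-16-acetoxylabda-7,13-dien-15-oate, via acetoxymethylzinc bromide 15 (not isolated)
Conditions: BrCH2OAc, Zn dust, LiCl, THF, 10 °C; then 13, Pd(PPh3)4 (5 mol%), THF, 0 °C to rt
Reagents that add atoms: bromomethyl acetate (compound 14), CC(=O)OCBr
Why: Proposed new method: a Negishi coupling of an α-acyloxyalkylzinc halide used as an acetoxymethyl carbanion (hydroxymethyl anion) equivalent, so that the O-bearing C16, which is normally electrophilic, is joined as a nucleophile to C13, the normally electrophilic β-carbon of the enoate, and since oxidative addition of zerovalent palladium to the vinyl triflate, transmetalation and reductive elimination all go with retention the CH2OAc group ends cis to the ester (13Z); the closest known reactions are the (pivaloyloxymethyl)zinc iodide chemistry of Knochel and Negishi couplings of functionalised alkylzinc halides with β-keto ester enol triflates.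

**Step 10**
Reactants: 16 tert-butyl (5R,9R,10R,13Z)-16-acetoxylabda-7,13-dien-15-oate
Product: 17 tert-butyl (5R,9R,10S,13Z)-16-acetoxy-6-oxolabda-7,13-dien-15-oate
Conditions: CrO3, 3,5-dimethylpyrazole, CH2Cl2, −20 °C
Reagents that add atoms: chromium trioxide, O=[Cr](=O)=O
Why: In this allylic oxidation with hexavalent chromium and 3,5-dimethylpyrazole (Salmond type) C6 is the only allylic methylene of the electron-rich ring alkene, so oxidation there gives the 7-en-6-one while the electron-poor side-chain enoate is not attacked and C5, C9 and C10 are untouched.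

**Step 11**
Reactants: 17 tert-butyl (5R,9R,10S,13Z)-16-acetoxy-6-oxolabda-7,13-dien-15-oate
Product: 18 (5R,9R,10S,13Z)-16-acetoxy-6-oxolabda-7,13-dien-15-oic acid (target, ent-labdane series)
Conditions: CF3CO2H/CH2Cl2 (1:4), 0 °C, 1 h
Reagents that add atoms: none
Why: Acidolysis of the tert-butyl ester (E1 loss of isobutene) frees the acid without touching the primary allylic acetate or the enone, and short exposure at 0 °C avoids lactonisation of the Z-acetoxy acid.

**Compound list**
1 | (2E,6E)-farnesol | CC(C)=CCC/C(C)=C/CC/C(C)=C/CO | starting material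
2 | (2E,6E)-farnesyl bromide | CC(C)=CCC/C(C)=C/CC/C(C)=C/CBr | intermediate
3 | acetic acid | CC(=O)O | starting material
4 | dilithium acetate dianion | [Li+].[Li+].[CH2-]C([O-])=O | intermediate
5 | (4E,8E)-5,9,13-trimethyltetradeca-4,8,12-trienoic acid | CC(C)=CCC/C(C)=C/CC/C(C)=C/CCC(=O)O | intermediate
6 | ent-ambreinolide, (5R,8S,9S,10R)-14,15,16-trinorlabdan-13,8-olide | O=C1CC[C@@H]2[C@@](C)(O1)CC[C@@H]3C(C)(C)CCC[C@@]23C | intermediate
7 | (5R,8S,9S,10R)-8-hydroxy-N-methoxy-N-methyl-14,15,16-trinorlabdan-13-amide | CON(C)C(=O)CC[C@@H]1[C@@](C)(O)CC[C@@H]2C(C)(C)CCC[C@@]12C | intermediate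
8 | (5R,9R,10R)-N-methoxy-N-methyl-14,15,16-trinorlabd-8(17)-en-13-amide | CON(C)C(=O)CC[C@@H]1C(=C)CC[C@@H]2C(C)(C)CCC[C@@]12C | intermediate
9 | (5R,9R,10R)-N-methoxy-N-methyl-14,15,16-trinorlabd-7-en-13-amide | CON(C)C(=O)CC[C@@H]1C(C)=CC[C@@H]2C(C)(C)CCC[C@@]12C | intermediate
10 | tert-butyl acetate | CC(=O)OC(C)(C)C | starting material
11 | lithium tert-butyl acetate enolate | [Li+].C=C([O-])OC(C)(C)C | intermediate
12 | tert-butyl (5R,9R,10R)-13-oxo-16-norlabd-7-en-15-oate | CC(C)(C)OC(=O)CC(=O)CC[C@@H]1C(C)=CC[C@@H]2C(C)(C)CCC[C@@]12C | intermediate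
13 | tert-butyl (5R,9R,10R,13Z)-13-[(trifluoromethylsulfonyl)oxy]-16-norlabda-7,13-dien-15-oate | CC(C)(C)OC(=O)/C=C(\OS(=O)(=O)C(F)(F)F)CC[C@@H]1C(C)=CC[C@@H]2C(C)(C)CCC[C@@]12C | intermediate
14 | bromomethyl acetate | CC(=O)OCBr | starting material
15 | acetoxymethylzinc bromide | CC(=O)OC[Zn]Br | intermediate
16 | tert-butyl (5R,9R,10R,13Z)-16-acetoxylabda-7,13-dien-15-oate | CC(=O)OC/C(=C\C(=O)OC(C)(C)C)CC[C@@H]1C(C)=CC[C@@H]2C(C)(C)CCC[C@@]12C | intermediate
17 | tert-butyl (5R,9R,10S,13Z)-16-acetoxy-6-oxolabda-7,13-dien-15-oate | CC(=O)OC/C(=C\C(=O)OC(C)(C)C)CC[C@@H]1C(C)=CC(=O)[C@@H]2C(C)(C)CCC[C@@]12C | intermediate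
18 | (5R,9R,10S,13Z)-16-acetoxy-6-oxolabda-7,13-dien-15-oic acid | CC(=O)OC/C(=C\C(=O)O)CC[C@@H]1C(C)=CC(=O)[C@@H]2C(C)(C)CCC[C@@]12C | target

**Step count and risks**
Total step count: 11. Longest linear sequence: 11 steps (1 to 18); the zinc reagent and the enolates are made in the flask.

The three steps most likely to fail:

Step 3 (enantioselective bicyclisation). The precedent is for the lower homologue (homofarnesic acid to sclareolide) and ee values of this reagent class are typically 75–90%, so ee or conversion may fall short. Fallback, setting out from acid 5: switch from proton to iodonium initiation, using N-iodosuccinimide with a stoichiometric chiral BINOL-derived phosphoramidite promoter in toluene at −40 °C. This gives the iodo lactone 3-iodo-ent-ambreinolide F1 (iodine equatorial on C3, cis to the C10 methyl). Radical deiodination (Bu3SnH, AIBN, toluene, 80 °C) then returns to lactone 6.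

Step 9 (key coupling). The acetoxymethylzinc reagent may be unstable, and the allylic acetate product could ionise with zerovalent palladium, eroding yield or Z geometry. Fallback, setting out from enol triflate 13: a Stille coupling with tributyl[(4-methoxybenzyloxy)methyl]stannane, a protected hydroxymethyl anion equivalent (Pd(PPh3)4, LiCl, CuI, THF, 60 °C). This gives the ether tert-butyl (13Z)-16-(4-methoxybenzyloxy)-ent-labda-7,13-dien-15-oate F2, which is inert to palladium. DDQ in CH2Cl2/pH 7 buffer at 0 °C frees the alcohol tert-butyl (13Z)-16-hydroxy-ent-labda-7,13-dien-15-oate F3, which is acetylated at once (Ac2O, pyridine, DMAP, 0 °C) before it can lactonise, coming back at 16.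

Step 10 (late allylic oxidation). Competing attack at C9–H (giving the 8-en-7-one) or on the side chain would cost advanced material. Fallback, setting out from Weinreb amide 9: oxidise early on this simple intermediate with t-BuOOH and Rh2(C6H10NO)4 (dirhodium tetracaprolactamate), K2CO3, CH2Cl2, rt, to give the enone amide (5R,9R,10S)-N-methoxy-N-methyl-6-oxo-14,15,16-trinorlabd-7-en-13-amide F4, where isomers are easily separated. Acylation of enolate 11 (3 equiv, the first protecting the enone as its dienolate) gives tert-butyl 6,13-dioxo-16-nor-ent-labd-7-en-15-oate F5. Triflation as in step 8 gives tert-butyl (13Z)-6-oxo-13-[(trifluoromethylsulfonyl)oxy]-16-nor-ent-labda-7,13-dien-15-oate F6, and coupling with 15 as in step 9 comes back at 17.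

**Further compounds**
F1 | step 3 | 3-iodo-ent-ambreinolide (iodine equatorial, cis to the C10 methyl) | O=C1CC[C@@H]2[C@@](C)(O1)CC[C@@H]3C(C)(C)[C@H](I)CC[C@@]23C
F2 | step 9 | tert-butyl (13Z)-16-(4-methoxybenzyloxy)-ent-labda-7,13-dien-15-oate | COc1ccc(COC/C(=C\C(=O)OC(C)(C)C)CC[C@@H]2C(C)=CC[C@@H]3C(C)(C)CCC[C@@]23C)cc1
F3 | step 9 | tert-butyl (13Z)-16-hydroxy-ent-labda-7,13-dien-15-oate | OC/C(=C\C(=O)OC(C)(C)C)CC[C@@H]1C(C)=CC[C@@H]2C(C)(C)CCC[C@@]12C
F4 | step 10 | (5R,9R,10S)-N-methoxy-N-methyl-6-oxo-14,15,16-trinorlabd-7-en-13-amide | CON(C)C(=O)CC[C@@H]1C(C)=CC(=O)[C@@H]2C(C)(C)CCC[C@@]12C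
F5 | step 10 | tert-butyl 6,13-dioxo-16-nor-ent-labd-7-en-15-oate | CC(C)(C)OC(=O)CC(=O)CC[C@@H]1C(C)=CC(=O)[C@@H]2C(C)(C)CCC[C@@]12C
F6 | step 10 | tert-butyl (13Z)-6-oxo-13-[(trifluoromethylsulfonyl)oxy]-16-nor-ent-labda-7,13-dien-15-oate | CC(C)(C)OC(=O)/C=C(\OS(=O)(=O)C(F)(F)F)CC[C@@H]1C(C)=CC(=O)[C@@H]2C(C)(C)CCC[C@@]12C
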